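**Retrosynthetic overview**

1. Labels: ring A is the methoxy-dimethyl benzoyl ring, ring B the seven-membered lactone, ring D the five-membered lactol; ring C is the hexasubstituted ring with Ca (ether O), Cb (lactone O of ring B), Cc (CH3), Cd (OH), Ce (carboxyl carbon) and Cf (lactol carbon). The strategy rests on Ca being para to the phenol carbon Cd and directly bonded to Cb.
2. Ring D and its stereocentre: the (R)-lactol comes from its (R)-propanoate, set by acylative dynamic kinetic resolution of the racemic lactol, which forms on hydrogenolysis of an ortho-formyl benzyl ester.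
3. Ring B (Cb–O bond): 1,2-acyloxy shift with ring expansion of a spiro quinol ester (six-membered spiro benzodioxinone at Ca) that lacks the Cb oxygen.
4. Spiro C–O bond at Ca: PhI(OAc)2 spirolactonisation of a 2-aryloxybenzoic acid; its diaryl ether comes from an Ullmann coupling of a ring A phenol (from atraric acid) with a ring C bromide (from 3-methylsalicylic acid).
5. Ring order: A and C are bought; the spiro six-membered ring is closed first, then ring B together with aromatic ring C (key step), then ring D.

Key step: step 11

Remark on the chemistry (assumption): the lactol carbon of ring D can epimerise by ring–chain tautomerism, so it is fixed last as an ester, and the free (R)-lactol is assumed to hold its configuration when released and kept in neutral, aprotic, cold medium.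

**Route**

Step 1
Reactants: 1 atraric acid (methyl 2,4-dihydroxy-3,6-dimethylbenzoate)
Product: 2 methyl 2-hydroxy-4-methoxy-3,6-dimethylbenzoate
Conditions: MeI (1.1 equiv), K2CO3, acetone, reflux
Reagents that add atoms: iodomethane, CI
Why: Williamson O-methylation should take place only at the 4-OH, because the 2-OH is hydrogen-bonded to the ester carbonyl and flanked by the C-3 methyl group.

Step 2
Reactants: 2 methyl 2-hydroxy-4-methoxy-3,6-dimethylbenzoate
Product: 3 2-hydroxy-4-methoxy-3,6-dimethylbenzoic acid
Conditions: KOH, DMSO/H2O, 80 °C; then aq. HCl, 0 °C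
Reagents that add atoms: potassium hydroxide, [K+].[OH-]
Why: Saponification (BAc2) of the hindered salicylate should proceed with hot hydroxide in DMSO, and cold acidification is used because electron-rich salicylic acids decarboxylate in warm acid.

Step 3
Reactants: 3 2-hydroxy-4-methoxy-3,6-dimethylbenzoic acid
Product: 4 allyl 2-hydroxy-4-methoxy-3,6-dimethylbenzoate
Conditions: allyl bromide, KHCO3, DMF, rt
Reagents that add atoms: allyl bromide, C=CCBr
Why: SN2 alkylation of the carboxylate should give only the ester, since hydrogencarbonate does not ionise the chelated phenol.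

Step 4
Reactants: 5 3-methylsalicylic acid (2-hydroxy-3-methylbenzoic acid)
Product: 6 5-bromo-2-hydroxy-3-methylbenzoic acid
Conditions: Br2, AcOH, rt
Reagents that add atoms: bromine, BrBr
Why: Electrophilic aromatic bromination should go para to the phenol OH (C-5), the only strongly activated free position because C-3 is blocked by methyl.

Step 5
Reactants: 6 5-bromo-2-hydroxy-3-methylbenzoic acid
Product: 7 benzyl 5-bromo-2-hydroxy-3-methylbenzoate
Conditions: BnBr, KHCO3, DMF, rt
Reagents that add atoms: benzyl bromide, BrCc1ccccc1
Why: SN2 alkylation of the carboxylate under weak base should leave the hydrogen-bonded phenol untouched.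

Step 6
Reactants: 7 benzyl 5-bromo-2-hydroxy-3-methylbenzoate
Product: 8 benzyl 2-(allyloxy)-5-bromo-3-methylbenzoate
Conditions: allyl bromide, K2CO3, DMF, 50 °C
Reagents that add atoms: allyl bromide, C=CCBr
Why: Williamson etherification with the stronger base masks the phenol, which would otherwise deactivate the bromide and compete as nucleophile in the ether coupling; both ortho positions are blocked, so no Claisen rearrangement can follow.

Step 7
Reactants: 8 benzyl 2-(allyloxy)-5-bromo-3-methylbenzoate
Product: 10 benzyl 2-(allyloxy)-5-bromo-6-formyl-3-methylbenzoate, via arylmagnesium chloride 9 (not isolated)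
Conditions: TMPMgCl·LiCl (1.2 equiv), THF, −20 °C; then DMF, −20 °C to rt; aq. NH4Cl
Reagents that add atoms: N,N-dimethylformamide, CN(C)C=O
Why: Directed ortho-magnesiation with the hindered amide base should occur at C-6, between the coordinating ester and the acidifying bromine, and the aryl Grignard is then formylated with DMF; the amide base does not exchange bromine and the ortho-bromo arylmagnesium should not eliminate to an aryne at −20 °C.

Step 8
Reactants: 4 allyl 2-hydroxy-4-methoxy-3,6-dimethylbenzoate; 10 benzyl 2-(allyloxy)-5-bromo-6-formyl-3-methylbenzoate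
Product: 11 allyl 2-[4-(allyloxy)-3-(benzyloxycarbonyl)-2-formyl-5-methylphenoxy]-4-methoxy-3,6-dimethylbenzoate
Conditions: CuI (10 mol%), picolinic acid (20 mol%), K3PO4, DMSO, 90 °C
Reagents that add atoms: none
Why: Ligand-accelerated Ullmann diaryl ether synthesis should be helped by the ortho-formyl group of the bromide, and because Cb still carries hydrogen only three ortho substituents flank the new C–O bond.

Step 9
Reactants: 11 allyl 2-[4-(allyloxy)-3-(benzyloxycarbonyl)-2-formyl-5-methylphenoxy]-4-methoxy-3,6-dimethylbenzoate
Product: 12 2-[3-(benzyloxycarbonyl)-2-formyl-4-hydroxy-5-methylphenoxy]-4-methoxy-3,6-dimethylbenzoic acid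
Conditions: Pd(PPh3)4 (5 mol%), sodium p-toluenesulfinate (TolSO2Na, 2.5 equiv), THF/MeOH, rt; then dil. HCl
Reagents that add atoms: none
Why: Tsuji–Trost-type deallylation: zerovalent palladium ionises both the allyl ester and the electron-poor aryl allyl ether to π-allyl complexes that the sulfinate traps, while the benzyl ester, aldehyde and diaryl ether are inert.

Step 10
Reactants: 12 2-[3-(benzyloxycarbonyl)-2-formyl-4-hydroxy-5-methylphenoxy]-4-methoxy-3,6-dimethylbenzoic acid
Product: 13 racemic spiro quinol ester: 2'-formyl-3'-(benzyloxycarbonyl)-5'-methyl-7-methoxy-5,8-dimethylspiro[4H-1,3-benzodioxin-2,1'-cyclohexa-2',5'-diene]-4,4'-dione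
Conditions: PhI(OAc)2 (1.1 equiv), CH2Cl2/(CF3)2CHOH 4:1, 0 °C; rapid filtration through neutral silica
Reagents that add atoms: none
Why: Oxidative dearomatisation with trivalent iodine (spirolactonisation of a para-oxygenated phenol): after ligand exchange at the ring C phenol, the ring A carboxylate, held beside the ether oxygen, should close the six-membered ring at the para carbon Ca, whose aryloxy group best stabilises the positive charge, to give the racemic quinone mono(acyl aryl) ketal.

Step 11
Reactants: 13 racemic spiro quinol ester
Product: 15 benzyl 6-formyl-8-hydroxy-3-methoxy-1,4,9-trimethyl-11-oxo-11H-dibenzo[b,e][1,4]dioxepine-7-carboxylate (depsidone with Cf–CHO and Ce–CO2Bn and Cd–OH), via bridged dioxolanylium ion 14 (not isolated)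
Conditions: BF3·OEt2 (1.5 equiv), dry CH2Cl2, −40 to 0 °C; then aq. NaHCO3
Reagents that add atoms: none
Why: Proposed new method: BF3 binds the dienone oxygen and makes the β-carbon Cb electrophilic; the carbonyl oxygen of the spiro ester adds to Cb to give the Ca–Cb-bridged 1,3-dioxolan-2-ylium ion 14, whose Ca–O bond then opens to an aryloxy-stabilised cation, and loss of the Cb proton rearomatises ring C with the acyloxy group on Cb. The closest known reaction type is the acid-promoted 1,2-acyloxy shift of para-quinol esters (a dienone–phenol-type rearrangement through an acyloxonium bridge), which here takes place inside a spiro ring and so becomes a ring expansion. Ring B, the seven-membered dioxepinone, is closed by this 1,2-shift of the ester oxygen from Ca to Cb (six- to seven-membered ring expansion through the five-membered bridge), and ring C becomes aromatic in the same event. No stereocentre is formed and the spiro centre is destroyed, so racemic 13 suffices. The step needs the acyloxy and not the aryloxy oxygen to migrate, and to Cb and not Cf: only the ester carbonyl can bridge through a five-membered ring (the ether oxygen would have to form a three-membered oxonium ion), and only Cb carries a hydrogen whose loss gives the phenol, so a bridge to the formyl-bearing Cf can only revert.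

Step 12
Reactants: 15 depsidone aldehyde benzyl ester
Product: 17 racemic lactol (constitution of the target), via formyl acid 16 (not isolated)
Conditions: H2 (1 atm), 10% Pd/C, EtOAc, rt
Reagents that add atoms: none
Why: Hydrogenolysis of the benzyl ester frees the acid on Ce, which should close onto the ortho-formyl group on Cf by ring–chain tautomerism to the five-membered lactol (ring D); the hindered aldehyde and the lactone should survive a short exposure.

Step 13
Reactants: 17 racemic lactol
Product: 18 (R)-lactol propanoate (O-propanoyl ester at the lactol carbon; ring C phenol free)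
Conditions: HyperBTM (5 mol%, enantiomer chosen for (R)-18), (EtCO)2O (1.2 equiv), iPr2NEt, CHCl3, 0 °C
Reagents that add atoms: propanoic anhydride, CCC(=O)OC(=O)CC
Why: Isothiourea-catalysed acylative dynamic kinetic resolution: the amine base interconverts the lactol enantiomers through the open formyl carboxylate while the chiral acyl isothiouronium ion acylates one of them faster, which sets the (R) centre under catalyst control (which hand of HyperBTM does so is not assigned in advance); the chelated, doubly ortho-substituted phenol is expected to react much more slowly than the lactol OH.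

Step 14
Reactants: 18 (R)-lactol propanoate
Product: 19 CNP0255863.1, the (R)-lactol
Conditions: Candida antarctica lipase B (immobilised), n-BuOH (3 equiv), dry t-BuOMe, 25 °C; filtration and evaporation below rt
Reagents that add atoms: none
Why: Lipase-catalysed transesterification (butanolysis) cleaves the acyl–oxygen bond of the small propanoyl group, so the lactol C–O bonds and the (R) configuration are untouched, the base-free and water-poor medium avoids the open carboxylate through which the lactol would racemise, and the bulky ring B lactone should not fit the enzyme.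

**Compound list**

1 | atraric acid (methyl 2,4-dihydroxy-3,6-dimethylbenzoate) | COC(=O)c1c(C)cc(O)c(C)c1O | starting material
2 | methyl 2-hydroxy-4-methoxy-3,6-dimethylbenzoate | COC(=O)c1c(C)cc(OC)c(C)c1O | intermediate
3 | 2-hydroxy-4-methoxy-3,6-dimethylbenzoic acid | COc1cc(C)c(C(=O)O)c(O)c1C | intermediate
4 | allyl 2-hydroxy-4-methoxy-3,6-dimethylbenzoate | C=CCOC(=O)c1c(C)cc(OC)c(C)c1O | intermediate
5 | 3-methylsalicylic acid | Cc1cccc(C(=O)O)c1O | starting material
6 | 5-bromo-2-hydroxy-3-methylbenzoic acid | Cc1cc(Br)cc(C(=O)O)c1O | intermediate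
7 | benzyl 5-bromo-2-hydroxy-3-methylbenzoate | Cc1cc(Br)cc(C(=O)OCc2ccccc2)c1O | intermediate
8 | benzyl 2-(allyloxy)-5-bromo-3-methylbenzoate | C=CCOc1c(C)cc(Br)cc1C(=O)OCc1ccccc1 | intermediate
9 | arylmagnesium chloride (C-6 magnesiated 8, LiCl complex) | C=CCOc1c(C)cc(Br)c([Mg]Cl)c1C(=O)OCc1ccccc1 | intermediate
10 | benzyl 2-(allyloxy)-5-bromo-6-formyl-3-methylbenzoate | C=CCOc1c(C)cc(Br)c(C=O)c1C(=O)OCc1ccccc1 | intermediate
11 | allyl 2-[4-(allyloxy)-3-(benzyloxycarbonyl)-2-formyl-5-methylphenoxy]-4-methoxy-3,6-dimethylbenzoate | C=CCOC(=O)c1c(C)cc(OC)c(C)c1Oc1cc(C)c(OCC=C)c(C(=O)OCc2ccccc2)c1C=O | intermediate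
12 | 2-[3-(benzyloxycarbonyl)-2-formyl-4-hydroxy-5-methylphenoxy]-4-methoxy-3,6-dimethylbenzoic acid | COc1cc(C)c(C(=O)O)c(Oc2cc(C)c(O)c(C(=O)OCc3ccccc3)c2C=O)c1C | intermediate
13 | racemic spiro quinol ester (spiro benzodioxinone dienone) | COc1cc(C)c2c(c1C)OC1(OC2=O)C=C(C)C(=O)C(C(=O)OCc2ccccc2)=C1C=O | intermediate
14 | bridged 1,3-dioxolan-2-ylium ion across Ca–Cb (BF3-bound dienolate, racemic) | COc1cc(C)c2c(c1C)OC13O[C+]2OC1C(C)=C(O[B-](F)(F)F)C(C(=O)OCc1ccccc1)=C3C=O | intermediate
15 | benzyl 6-formyl-8-hydroxy-3-methoxy-1,4,9-trimethyl-11-oxo-11H-dibenzo[b,e][1,4]dioxepine-7-carboxylate | COc1cc(C)c2c(c1C)Oc1c(C=O)c(C(=O)OCc3ccccc3)c(O)c(C)c1OC2=O | intermediate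
16 | formyl acid (open form of the lactol) | COc1cc(C)c2c(c1C)Oc1c(C=O)c(C(=O)O)c(O)c(C)c1OC2=O | intermediate
17 | racemic lactol | COc1cc(C)c2c(c1C)Oc1c(c(C)c(O)c3c1C(O)OC3=O)OC2=O | intermediate
18 | (R)-lactol propanoate | COc1cc(C)c2c(c1C)Oc1c(c(C)c(O)c3c1[C@H](OC(=O)CC)OC3=O)OC2=O | intermediate
19 | CNP0255863.1, (R)-lactol | COc1cc(C)c2c(c1C)Oc1c(c(C)c(O)c3c1[C@H](O)OC3=O)OC2=O | target

**Step count**

Total: 14 steps. Longest linear sequence: 11 steps (5 to 19, steps 4–14).

**Steps most likely to fail**

Step 11 (key step). The acyl ketal may ionise back to the phenoxenium ion and be hydrolysed to quinone and ring A acid on work-up, or BF3 may be held at the aldehyde and ester oxygens without any migration. The fallback uses known chemistry, sets out from phenol 4 and returns at 15; the Cb oxygen is brought in with the ring C building block and ring B is closed by lactonisation. Commercial 2,4-dihydroxy-3-methylbenzoic acid (Cc1c(O)ccc(C(=O)O)c1O) is brominated (Br2, AcOH) to 5-bromo-2,4-dihydroxy-3-methylbenzoic acid F1, esterified (BnBr, KHCO3, DMF) to benzyl 5-bromo-2,4-dihydroxy-3-methylbenzoate F2, and allylated twice (allyl bromide, K2CO3, DMF) to benzyl 2,4-bis(allyloxy)-5-bromo-3-methylbenzoate F3. Magnesiation at its only ring hydrogen and formylation (TMPMgCl·LiCl, THF, −20 °C; DMF) give benzyl 2,4-bis(allyloxy)-5-bromo-6-formyl-3-methylbenzoate F4. Ullmann coupling of F4 with 4 (CuI, picolinic acid, K3PO4, DMSO, 100 °C) should give the tris-allyl diaryl ether F5; this ether has four ortho substituents, and the crowding is why the path is second choice. Pd(PPh3)4 with TolSO2Na removes the three allyl groups to give the acid diphenol F6. Carbodiimide lactonisation (dicyclohexylcarbodiimide, CH2Cl2, rt) onto the Cb hydroxyl, the only hydroxyl within reach of the ring A acid, gives 15.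

Step 14. The enzyme may turn over slowly on the bulky ester, the seven-membered lactone may be opened by butanol, and the configuration may erode by ring–chain tautomerism while the lactol is released. The fallback sets out from racemic lactol 17 and arrives directly at 19, bypassing steps 13 and 14. The enantiomers of 17 are separated by preparative supercritical-fluid chromatography on an amylose tris(3,5-dimethylphenylcarbamate) phase (CO2/MeOH with 0.1% HCO2H, 10 °C) and the (R)-enantiomer is collected as 19. The other enantiomer is returned to racemic 17 with a trace of iPr2NEt and resubmitted.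

Step 13. The ring C phenol may be acylated in competition with the lactol, and uncatalysed background acylation may erode the enantiocontrol. The fallback sets out from 15 and returns at 18, with the phenol masked during the resolution. Silylation of 15 (TBSOTf, 2,6-lutidine, CH2Cl2, 0 °C) gives the aryl silyl ether F7. Hydrogenolysis (H2, 10% Pd/C, EtOAc) gives the racemic silyl-protected lactol F8. The same isothiourea-catalysed acylation, now with a single hydroxyl present, gives the (R)-propanoate silyl ether F9. HF·pyridine (THF, 0 °C) removes the silyl group without touching the acylal and gives 18.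

**Further compounds**

F1 | step 11 | 5-bromo-2,4-dihydroxy-3-methylbenzoic acid | Cc1c(O)c(Br)cc(C(=O)O)c1O
F2 | step 11 | benzyl 5-bromo-2,4-dihydroxy-3-methylbenzoate | Cc1c(O)c(Br)cc(C(=O)OCc2ccccc2)c1O
F3 | step 11 | benzyl 2,4-bis(allyloxy)-5-bromo-3-methylbenzoate | C=CCOc1c(C)c(OCC=C)c(Br)cc1C(=O)OCc1ccccc1
F4 | step 11 | benzyl 2,4-bis(allyloxy)-5-bromo-6-formyl-3-methylbenzoate | C=CCOc1c(C)c(OCC=C)c(Br)c(C=O)c1C(=O)OCc1ccccc1
F5 | step 11 | allyl 2-[4,6-bis(allyloxy)-3-(benzyloxycarbonyl)-2-formyl-5-methylphenoxy]-4-methoxy-3,6-dimethylbenzoate | C=CCOC(=O)c1c(C)cc(OC)c(C)c1Oc1c(OCC=C)c(C)c(OCC=C)c(C(=O)OCc2ccccc2)c1C=O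
F6 | step 11 | 2-[3-(benzyloxycarbonyl)-2-formyl-4,6-dihydroxy-5-methylphenoxy]-4-methoxy-3,6-dimethylbenzoic acid | COc1cc(C)c(C(=O)O)c(Oc2c(O)c(C)c(O)c(C(=O)OCc3ccccc3)c2C=O)c1C
F7 | step 13 | tert-butyldimethylsilyl ether of 15 at the Cd oxygen | COc1cc(C)c2c(c1C)Oc1c(C=O)c(C(=O)OCc3ccccc3)c(O[Si](C)(C)C(C)(C)C)c(C)c1OC2=O
F8 | step 13 | racemic lactol with the Cd oxygen silylated | COc1cc(C)c2c(c1C)Oc1c(c(C)c(O[Si](C)(C)C(C)(C)C)c3c1C(O)OC3=O)OC2=O
F9 | step 13 | (R)-lactol propanoate with the Cd oxygen silylated | COc1cc(C)c2c(c1C)Oc1c(c(C)c(O[Si](C)(C)C(C)(C)C)c3c1[C@H](OC(=O)CC)OC3=O)OC2=O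
F0 | step 14 | none | none
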